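The earlier runs and the new flask were computed for an exercise; noise was put on by code.

**Charge ratio.** Blue holds 500 units of free monomer per pre-initiator charged, its charge ratio, and green holds 112. If each pre-initiator begins at most one chain, the pre-initiator charge caps the number of chains begun. The balance then reads: average length = monomer in chains (as a fraction of the free monomer charged) × charge ratio ÷ f, where f is the share of the pre-initiator charge that has begun chains. With the whole charge begun, this gives the floor length.

| flask | free monomer | pre-initiator | remark | time |
|---|---|---|---|---|
| dusk | 3 M | 0.13 mol% | run made earlier |  |
| autumn | 3 M | 0.68 mol% | run made earlier |  |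
| green | 3.0 M | 0.89 mol% |  | 2.0 h |
| blue | 3.0 M | 0.2 mol% |  | 2.0 h |

| run | time / min | monomer in chains / % | free monomer / % |
|---|---|---|---|
| dusk | 6.00 | 0 | 99.4 |
| dusk | 15.0 | 0.3 | 100.0 |
| dusk | 40.0 | 0.6 | 97.5 |
| dusk | 80.0 | 5.0 | 93.7 |
| autumn | 6.00 | 0 | 100.4 |
| autumn | 15.0 | 1.6 | 99.4 |
| autumn | 40.0 | 5.9 | 93.1 |
| autumn | 80.0 | 23.0 | 75.8 |

(readings scatter by 1 percentage point)

- the average divides the monomer in chains by the number of chains begun, living and dead together
- what was read earlier has a scatter of 1 percentage point, one standard deviation
- the earlier runs do not show the number of chains; that part of a forecast is a guess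

1. which of the two ends with the longer chains by the average number of monomer units in a chain (chains begun, living or dead) ("neither" if they lie within 10%) (green / blue / neither)
2. average number of monomer units in a chain (chains begun, living or dead) at the end, green
3. average number of monomer units in a chain (chains begun, living or dead) at the end, blue

**Dusk against autumn.** At 80.0 min, autumn has 5.23 times dusk's loading and 4.60 times its monomer in chains. The floor lengths are 38.5 for dusk and 33.8 for autumn, and a scatter of 1 percentage point on dusk's 5.0% cannot separate them. Both runs were charged with 3 M of free monomer, of which autumn has kept 75.8% and dusk 93.7%; the heavier charge in autumn is that of pre-initiator. If pre-initiator starts in proportion to its own charge, green and blue share one f at 2.0 h. The length ratio is then the floor ratio, and autumn's lower floor, a reading within the scatter, points to blue, the lighter charge, ending longer.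

**The forecast.** It names blue, with 240 for green (70 to 1000) and 320 for blue (90 to 1300). On f it says "The runs do not fix f" and guesses 0.25.

**The result.** Blue ends at 117 and green at 88.7, so the forecast's direction holds, while its green length stands 2.71 times too high.

    free monomer + initiator → living end + monomer in chains (k = 5.38 × 10⁻⁴ /M/s)
    free monomer + living end → monomer in chains + living end, rate k2*[living end]*[free monomer] (k = 0.0107 /M/s)
    pre-initiator → initiator (k = 1.78 × 10⁻⁴ /s)
    2 living end → dead end (k = 7.74 × 10⁻⁴ /M/s)

Blue's charge ratio gives a floor of 79.5, so f is 0.682. At 1.35 h in blue, pre-initiator has a half-life of 1.1 h and initiator one of 0.13 h, a far shorter time. At 2.00 h, 28% of blue's charge is still pre-initiator, 4.04% is initiator and the remaining 68.2% has begun chains. Blue read at 8.0 h keeps 0.59% pre-initiator, and there the same charge ratio gives a floor of 368 against a length of 372.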